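The array C5=C6–C7–C11(OH) (guaiane numbering, defined below) is read as an opened gem-dimethylcyclopropane. The terpene half therefore becomes (−)-α-gurjunene, joined at C4 to the o-quinone methide of grandinol. Everything rests on deleting the ring-fusion carbon C1 from the seven-membered ring (C1, C5–C10), which leaves the six-membered ring of carone, made from dihydrocarvone. The key step puts C1 back between C5 and C10 by a β-oxido carbenoid 1,2-shift. It exploits that the carbonyl carbon C5 is flanked by a non-enolisable, reluctantly migrating cyclopropane carbon (C6) and by the CHMe carbon C10, which migrates with retention. In one flask it gives the ring-expanded C5=C1 enolate, trapped as its silyl enol ether.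

Key step: step 3

Remark on numbering: C1 = ring-fusion CH, C2/C3 = cyclopentane CH2, C4 = quaternary carbon, C5 = ring-fusion sp2 carbon, C6 = vinylic CH, C7 = CH bearing C11 (CMe2OH), C8/C9 = CH2, C10 = CHMe.
Remark on the chemistry: commercial (+)-dihydrocarvone is a mixture of epimers at the methyl-bearing carbon. It is drawn as the (2R,5R) isomer because that centre is equilibrated in step 2.

Step 1
Reactants: 1 (+)-dihydrocarvone, (2R,5R)-2-methyl-5-(prop-1-en-2-yl)cyclohexan-1-one
Product: 2 (2R,5R)-5-(2-bromopropan-2-yl)-2-methylcyclohexan-1-one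
Conditions: HBr (33 % in AcOH), 0 °C
Reagents that add atoms: hydrogen bromide, Br
Why: Markovnikov hydrobromination of the 1,1-disubstituted alkene through the tertiary cation leaves the ketone and both stereocentres (C7, C10) untouched and creates no new one.

Step 2
Reactants: 2 (2R,5R)-5-(2-bromopropan-2-yl)-2-methylcyclohexan-1-one
Product: 3 carone, (1S,3R,6R)-3,7,7-trimethylbicyclo[4.1.0]heptan-2-one (3-methyl anti to the CMe2 bridge)
Conditions: KOH, MeOH, 0 °C → rt
Reagents that add atoms: none
Why: Intramolecular enolate alkylation (3-exo-tet) from the C6 enolate onto the tertiary bromide closes the cyclopropane, whose obligatory cis fusion sets C6 from C7, while the enolisable C10 equilibrates under the base toward the epimer with methyl anti to the CMe2 bridge, so both C10 epimers of 1 should converge on 3.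

Step 3
Reactants: 3 carone; 4 dibromomethane
Product: 8 [(1S,4R,7R)-4,8,8-trimethylbicyclo[5.1.0]oct-2-en-2-yl]oxy(trimethyl)silane, via dibromomethyl lithium alkoxide 5 (not isolated), via beta-oxido carbenoid 6 (not isolated), via ring-expanded lithium enolate 7 (not isolated)
Conditions: CH2Br2, LiTMP, THF, −78 °C; n-BuLi, −78 → 0 °C; TMSCl, −78 °C → rt
Reagents that add atoms: chlorotrimethylsilane, C[Si](C)(C)Cl
Why: LiCHBr2 (from 4 and LiTMP) adds to the C5 carbonyl of 3 from the face anti to the CMe2 bridge to give alkoxide 5, and Br/Li exchange with n-BuLi turns 5 into the β-oxido carbenoid 6, in which the alkoxide pushes a ring bond onto the carbenoid carbon as bromide leaves, so this carbon (C1) ends up between C5 and C10. The closest known reaction type is the β-oxido carbenoid ring enlargement of cycloalkanones in its one-flask form, a semipinacol-type 1,2-shift. No ring is closed by cyclisation: the six-membered ring C5–C10 becomes the seven-membered ring C1, C5–C10 by migration of C10 from C5 to C1 (bicyclo[4.1.0]heptane → bicyclo[5.1.0]octane). No lasting stereocentre is made (the carbinol centre of 5 is lost again and C1 becomes sp2), C10 migrates with retention and C6/C7 are not touched. The selectivity needed is migration of C10 rather than C6, and it is secured because this shift moves the carbon that best carries positive charge (2-methylcycloalkanones shift their CHMe carbon) while a cyclopropane carbon is among the poorest migrating groups. The shift delivers the C5=C1 lithium enolate 7 as a single regioisomer, which TMSCl fixes as 8.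

Step 4
Reactants: 8 [(1S,4R,7R)-4,8,8-trimethylbicyclo[5.1.0]oct-2-en-2-yl]oxy(trimethyl)silane; 9 methyl vinyl ketone (but-3-en-2-one)
Product: 11 (1S,3R,4R,7R)-4,8,8-trimethyl-3-(3-oxobutyl)bicyclo[5.1.0]octan-2-one, via adduct silyl enol ether 10 (not isolated)
Conditions: Sc(OTf)3 (10 mol %), CH2Cl2, −78 °C; then 1 M HCl, THF, 0 °C, brief
Reagents that add atoms: none
Why: In this Mukaiyama–Michael addition the enol silane should attack the Sc-activated enone through C1 from the face anti to the CMe2 bridge, whose endo methyl covers the other face (the bias known from 2-carene) and which is also the torsionally staggered approach past C10, so the chain ends up anti to the bridge and cis to the C10 methyl (C1 = R), a kinetic result that the cold, brief hydrolysis of 10 should not erode.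

Step 5
Reactants: 11 (1S,3R,4R,7R)-4,8,8-trimethyl-3-(3-oxobutyl)bicyclo[5.1.0]octan-2-one
Product: 12 (−)-α-gurjunene, (1aR,4R,4aR,7bS)-1,1,4,7-tetramethyl-1a,2,3,4,4a,5,6,7b-octahydro-1H-cyclopropa[e]azulene
Conditions: TiCl3(DME)1.5, Zn–Cu, DME, reflux, slow addition of 11
Reagents that add atoms: none
Why: Intramolecular McMurry coupling of the 1,5-diketone joins C4 to C5 and deoxygenates the titanium pinacolate to the tetrasubstituted cyclopentene, cyclopropyl ketones are known to couple without ring opening, no stereocentre is formed and the non-basic medium should leave C1 as set.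

Step 6
Reactants: 13 2-methylphloroglucinol (2-methylbenzene-1,3,5-triol); 14 isovaleryl chloride (3-methylbutanoyl chloride)
Product: 15 3-methyl-1-(2,4,6-trihydroxy-3-methylphenyl)butan-1-one
Conditions: AlCl3, CH2Cl2/MeNO2, 0 → 40 °C; aq. HCl work-up
Reagents that add atoms: none
Why: Friedel–Crafts acylation of the electron-rich triol takes place at one of its two equivalent free positions and the new acyl group deactivates the ring against a second acylation, with no stereocentre involved.

Step 7
Reactants: 15 3-methyl-1-(2,4,6-trihydroxy-3-methylphenyl)butan-1-one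
Product: 17 grandinol, 2,4,6-trihydroxy-3-methyl-5-(3-methylbutanoyl)benzaldehyde, via aryl iminium salt 16 (not isolated)
Conditions: POCl3, DMF, EtOAc, 0 °C → rt; then H2O, 50 °C
Reagents that add atoms: N,N-dimethylformamide, CN(C)C=O; water, O
Why: Vilsmeier–Haack formylation at the only free ring position gives iminium salt 16, which water hydrolyses to the aldehyde, with no stereocentre involved.

Step 8
Reactants: 12 (−)-α-gurjunene; 17 grandinol
Product: 21 target CNP0583424.1 (1R,4R,7R,10R in guaiane numbering), via o-quinone methide 18 (not isolated), via chroman 19 (not isolated), via regioisomeric chroman 20 (not isolated)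
Conditions: DDQ, MeNO2, 0 °C → rt; filter; then TsOH·H2O (cat.), THF/H2O, 0 °C
Reagents that add atoms: water, O
Why: DDQ dehydrogenates the ring methyl of 17 to o-quinone methide 18 (the known entry to euglobal-type adducts), which should add to C4=C5 of 12 in an asynchronous hetero-Diels–Alder reaction with its CH2 at C4, because charge then develops at the cyclopropylcarbinyl carbon C5, and from the face that carries H1, because there the arene stacks over a cyclopentene face bearing only hydrogens while C10 and the folded seven-membered ring block the other face (sets C4 = R), after which mild aqueous acid ionises the tertiary cyclopropylcarbinyl aryl ether of either regioisomer 19 or 20 and water opens the C6–C11 bond at C11 (cyclopropylcarbinyl-to-homoallyl rearrangement) to give C5=C6 and the tertiary alcohol with C7 untouched.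

Compound list
1 | (+)-dihydrocarvone, (2R,5R)-2-methyl-5-(prop-1-en-2-yl)cyclohexan-1-one | C[C@@H]1CC[C@H](CC1=O)C(C)=C | starting material
2 | (2R,5R)-5-(2-bromopropan-2-yl)-2-methylcyclohexan-1-one | C[C@@H]1CC[C@H](CC1=O)C(C)(C)Br | intermediate
3 | carone, (1S,3R,6R)-3,7,7-trimethylbicyclo[4.1.0]heptan-2-one | C[C@@H]1CC[C@@H]2[C@@H](C2(C)C)C1=O | intermediate
4 | dibromomethane | BrCBr | starting material
5 | lithium alkoxide of 2-(dibromomethyl)caran-2-ol, CHBr2 anti to the CMe2 bridge | C[C@@H]1CC[C@@H]2[C@@H](C2(C)C)[C@]1([O-])C(Br)Br.[Li+] | intermediate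
6 | β-oxido carbenoid, bromo(lithio)methyl lithium alkoxide | C[C@@H]1CC[C@@H]2[C@@H](C2(C)C)[C@]1([O-])C([Li])Br.[Li+] | intermediate
7 | lithium C5=C1 enolate of (1S,4R,7R)-4,8,8-trimethylbicyclo[5.1.0]octan-2-one | C[C@@H]1CC[C@@H]2[C@@H](C2(C)C)C([O-])=C1.[Li+] | intermediate
8 | [(1S,4R,7R)-4,8,8-trimethylbicyclo[5.1.0]oct-2-en-2-yl]oxy(trimethyl)silane | C[C@@H]1CC[C@@H]2[C@@H](C2(C)C)C(O[Si](C)(C)C)=C1 | intermediate
9 | methyl vinyl ketone | CC(=O)C=C | starting material
10 | Michael adduct with the side-chain ketone as its trimethylsilyl enol ether | C[C@@H]1CC[C@@H]2[C@@H](C2(C)C)C(=O)[C@@H]1CC=C(C)O[Si](C)(C)C | intermediate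
11 | (1S,3R,4R,7R)-4,8,8-trimethyl-3-(3-oxobutyl)bicyclo[5.1.0]octan-2-one | C[C@@H]1CC[C@@H]2[C@@H](C2(C)C)C(=O)[C@@H]1CCC(C)=O | intermediate
12 | (−)-α-gurjunene | C[C@@H]1CC[C@@H]2[C@@H](C2(C)C)C3=C(C)CC[C@H]13 | intermediate
13 | 2-methylphloroglucinol | Cc1c(O)cc(O)cc1O | starting material
14 | isovaleryl chloride | CC(C)CC(=O)Cl | starting material
15 | 3-methyl-1-(2,4,6-trihydroxy-3-methylphenyl)butan-1-one | CC(C)CC(=O)c1c(O)cc(O)c(C)c1O | intermediate
16 | aryl(dimethyl)iminium dichlorophosphate | CC(C)CC(=O)c1c(O)c(C=[N+](C)C)c(O)c(C)c1O.[O-]P(=O)(Cl)Cl | intermediate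
17 | grandinol | CC(C)CC(=O)c1c(O)c(C=O)c(O)c(C)c1O | intermediate
18 | o-quinone methide of grandinol | CC(C)CC(=O)C1=C(O)C(C=O)=C(O)C(=C)C1=O | intermediate
19 | chroman, CH2–C4 and O–C5 bonds both on the H1 face, ether oxygen next to the isovaleryl-bearing carbon | CC(C)CC(=O)c1c(O)c(C=O)c(O)c2c1O[C@@]3([C@H]4[C@@H](CC[C@@H](C)[C@H]3CC5)C4(C)C)[C@@]5(C)C2 | intermediate
20 | chroman, same terpene part, ether oxygen next to the formyl-bearing carbon | CC(C)CC(=O)c1c(O)c(C=O)c2O[C@@]3([C@H]4[C@@H](CC[C@@H](C)[C@H]3CC5)C4(C)C)[C@@]5(C)Cc2c1O | intermediate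
21 | CNP0583424.1 | CC(C)CC(=O)c1c(O)c(C=O)c(O)c(C[C@@]2(C)CC[C@H]3C2=C[C@H](C(C)(C)O)CC[C@H]3C)c1O | target

Total step count: 8. Longest linear sequence: 6 (steps 1–5 and 8).

Steps most likely to fail

**Step 8.** Several things may go wrong here.
- Capture of the quinone methide by a hindered tetrasubstituted alkene may be outrun by its self-condensation or by oxidation of the alkene with DDQ.
- The facial selectivity at C4 may be poor.
- The opened cation may lose a proton instead of taking up water.

The fallback sets out from 17 and 12 and comes back at 21; it separates oxidation from coupling. Compound 17 is oxidised with DDQ in methanol, which traps the quinone methide as 2,4,6-trihydroxy-3-(methoxymethyl)-5-(3-methylbutanoyl)benzaldehyde F1. Purified F1 is then heated with 12 in aqueous 1,4-dioxane at about 90 °C. Loss of methanol releases 18 slowly and at low concentration, with no oxidant and no added acid. The water present takes up the opened cation at C11 to give 21.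

**Step 3.** Migration of the cyclopropane carbon C6 in place of C10, or enolisation of the hindered ketone instead of carbonyl addition, would divert the material. The fallback sets out from 1 and comes back at 8; it enlarges the ring before the cyclopropane exists.
- The one-flask homologation (CH2Br2/LiTMP, n-BuLi, aqueous quench) is run on 1. Its unhindered carbonyl is flanked by CHMe and CH2, the case for which migration of the more substituted carbon is established. This should give (3R,6R)-3-methyl-6-(prop-1-en-2-yl)cycloheptan-1-one F2.
- HBr in AcOH gives (3R,6R)-6-(2-bromopropan-2-yl)-3-methylcycloheptan-1-one F3.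
- KOH in MeOH closes the cyclopropane from the C6 enolate, the three-membered closure being faster than the bridging alternative from C1. The product is (1S,4R,7R)-4,8,8-trimethylbicyclo[5.1.0]octan-2-one F4.
- LDA/TMSCl, which can enolise F4 only toward C1, gives 8.

**Step 4.** The enone may enter trans to the neighbouring C10 methyl instead of anti to the bridge. The centre may also epimerise later toward the more stable 1,10-trans arrangement. The fallback sets out from 8 and comes back at 11; it sets C1 by protonation instead of C–C bond formation, which turns the same facial bias round. The epimer formed in that case, (1S,3S,4R,7R)-4,8,8-trimethyl-3-(3-oxobutyl)bicyclo[5.1.0]octan-2-one F5, is converted with TMSOTf/Et3N into the bis(trimethylsilyl enol ether) F6, in which C1 is sp2. Kinetic C-protonation with cold dilute HCl in THF should place hydrogen on the face the enone had used, which leaves the chain on the other face and gives 11.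

Further compounds
F1 | step 8 | 2,4,6-trihydroxy-3-(methoxymethyl)-5-(3-methylbutanoyl)benzaldehyde | CC(C)CC(=O)c1c(O)c(C=O)c(O)c(COC)c1O
F2 | step 3 | (3R,6R)-3-methyl-6-(prop-1-en-2-yl)cycloheptan-1-one | C[C@@H]1CC[C@H](CC(=O)C1)C(C)=C
F3 | step 3 | (3R,6R)-6-(2-bromopropan-2-yl)-3-methylcycloheptan-1-one | C[C@@H]1CC[C@H](CC(=O)C1)C(C)(C)Br
F4 | step 3 | (1S,4R,7R)-4,8,8-trimethylbicyclo[5.1.0]octan-2-one | C[C@@H]1CC[C@@H]2[C@@H](C2(C)C)C(=O)C1
F5 | step 4 | (1S,3S,4R,7R)-4,8,8-trimethyl-3-(3-oxobutyl)bicyclo[5.1.0]octan-2-one | C[C@@H]1CC[C@@H]2[C@@H](C2(C)C)C(=O)[C@H]1CCC(C)=O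
F6 | step 4 | bis(trimethylsilyl enol ether) of F5 (ring C5=C1 and side-chain C3=C4) | C[C@@H]1CC[C@@H]2[C@@H](C2(C)C)C(O[Si](C)(C)C)=C1CC=C(C)O[Si](C)(C)C
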